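**Plan**
- The target (rings A to E in the order of its SMILES, no stereocentres) is cut at all four diaryl ether C–O bonds after a global O-demethylation. Each ring that has to act as an electrophile carries a formyl group that is later turned into a ring hydroxyl by Dakin oxidation.
- Enabling feature: in ring D the carbon bearing the ether oxygen to ring C is para, and the carbon bearing the ether oxygen to ring E is ortho, to the carbon of the middle hydroxyl. A formyl group on that carbon activates both positions, so ring D enters as 2,4-difluoro-6-methoxybenzaldehyde.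
- Forward: 3,5-difluorophenol gives this difluoroaldehyde, which serves twice. With the ring A phenol and then methoxide it gives the AB aldehyde, which Dakin oxidation turns into the AB phenol.
- The AB phenol displaces the fluoride of a ring C fluoroaldehyde, and a second Dakin oxidation gives the ABC phenol.
- Key union: the ABC phenoxide (para fluoride), then 3,4,5-trimethoxyphenoxide (ortho fluoride), on the difluoroaldehyde in one pot; Dakin oxidation and BBr3 finish.
- Stereochemistry: none to set; only the site order (para before ortho) has to be controlled.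

Key step: step 10

Remark on the chemistry: the free polyphenol is taken to be air-sensitive, so step 12 and its work-up are run under argon with degassed solvents.

**Step 1**
Reactants: 1 3,5-difluorophenol
Product: 3 2,4-difluoro-6-hydroxybenzaldehyde, via benzylic alcohol 2 (not isolated)
Conditions: MgCl2, Et3N, (CH2O)n, MeCN, reflux; then 1 M HCl
Reagents that add atoms: paraformaldehyde (as formaldehyde), C=O
Why: Casnati–Skattebøl ortho-formylation, in which the magnesium phenoxide delivers formaldehyde to the carbon next to oxygen (the two ortho sites of 1 are equivalent) and a second formaldehyde oxidises the benzylic alkoxide by hydride transfer.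

**Step 2**
Reactants: 3 2,4-difluoro-6-hydroxybenzaldehyde
Product: 4 2,4-difluoro-6-methoxybenzaldehyde
Conditions: MeI, K2CO3, acetone, 50 °C
Reagents that add atoms: iodomethane, CI
Why: Williamson O-methylation of the acidic salicylaldehyde hydroxyl, whose weakly nucleophilic phenoxide should be captured by MeI in acetone well before it can attack a fluoroarene.

**Step 3**
Reactants: 5 2,4,6-trimethoxybenzaldehyde
Product: 7 2,4,6-trimethoxyphenol, via aryl formate 6 (not isolated)
Conditions: 30% H2O2, cat. H2SO4, MeOH, 0 °C to rt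
Reagents that add atoms: hydrogen peroxide, OO
Why: Acid-catalysed Dakin oxidation, in which hydrogen peroxide adds to the formyl group, the electron-rich aryl group migrates to oxygen and the resulting formate is methanolysed in the same pot.

**Step 4**
Reactants: 7 2,4,6-trimethoxyphenol; 4 2,4-difluoro-6-methoxybenzaldehyde
Product: 9 2,6-dimethoxy-4-(2,4,6-trimethoxyphenoxy)benzaldehyde, via monofluoride 8 (not isolated)
Conditions: K2CO3, DMSO, 60 °C; then NaOMe, MeOH, 60 °C (one pot, argon)
Reagents that add atoms: sodium methoxide, [Na+].[O-]C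
Why: Two SNAr displacements through formyl-stabilised Meisenheimer anions, the doubly ortho-substituted phenoxide of 7 taking the more reactive and less shielded para fluoride and the small methoxide then the ortho fluoride, which also rehearses the site order needed in step 10.

**Step 5**
Reactants: 9 2,6-dimethoxy-4-(2,4,6-trimethoxyphenoxy)benzaldehyde
Product: 11 2,6-dimethoxy-4-(2,4,6-trimethoxyphenoxy)phenol, via aryl formate 10 (not isolated)
Conditions: 30% H2O2, cat. H2SO4, MeOH–CH2Cl2, rt
Reagents that add atoms: hydrogen peroxide, OO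
Why: Acid-catalysed Dakin oxidation of a 2,6-dimethoxy-4-aryloxybenzaldehyde, whose trioxygenated ring migrates readily to oxygen and whose formate is cleaved by methanol to the AB phenol.

**Step 6**
Reactants: 12 3,4,5-trimethoxyaniline
Product: 14 5-fluoro-1,2,3-trimethoxybenzene, via diazonium salt 13 (not isolated)
Conditions: NOBF4, 1,2-dichlorobenzene, 0 °C to rt; then 110 °C
Reagents that add atoms: nitrosonium tetrafluoroborate, N#[O+].F[B-](F)(F)F
Why: Balz–Schiemann reaction in one pot, in which NOBF4 diazotises the aniline and the aryldiazonium tetrafluoroborate loses N2 on heating, the aryl cation taking fluoride from BF4−.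

**Step 7**
Reactants: 14 5-fluoro-1,2,3-trimethoxybenzene
Product: 17 6-fluoro-2,3,4-trimethoxybenzaldehyde, via aryllithium 15 (not isolated), via hemiaminal alkoxide 16 (not isolated)
Conditions: n-BuLi, THF, −78 °C; DMF, −78 to 0 °C; then 1 M HCl
Reagents that add atoms: N,N-dimethylformamide, CN(C)C=O
Why: Directed ortho-metalation at the only kind of ring hydrogen in 14, which lies between fluorine and a methoxy group, followed by formylation of the aryllithium with DMF at −78 °C so that LiF is not lost to an aryne.

**Step 8**
Reactants: 11 2,6-dimethoxy-4-(2,4,6-trimethoxyphenoxy)phenol; 17 6-fluoro-2,3,4-trimethoxybenzaldehyde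
Product: 18 ABC aldehyde 6-[2,6-dimethoxy-4-(2,4,6-trimethoxyphenoxy)phenoxy]-2,3,4-trimethoxybenzaldehyde
Conditions: Cs2CO3, DMSO, 110 °C, argon
Reagents that add atoms: none
Why: SNAr through a formyl-stabilised Meisenheimer anion, in which the fluoride of 17 is ortho to the aldehyde, the two coplanar methoxy groups are meta to the reacting carbon and the para methoxy group is the middle one of three and twisted out of conjugation, while the hindrance sits on the phenoxide of 11, where this reaction type tolerates it.

**Step 9**
Reactants: 18 ABC aldehyde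
Product: 20 ABC phenol 6-[2,6-dimethoxy-4-(2,4,6-trimethoxyphenoxy)phenoxy]-2,3,4-trimethoxyphenol, via aryl formate 19 (not isolated)
Conditions: 30% H2O2, cat. H2SO4, MeOH–CH2Cl2, rt
Reagents that add atoms: hydrogen peroxide, OO
Why: Acid-catalysed Dakin oxidation of the only carbonyl group in 18, whose ring C, carrying oxygen at both ortho positions and the para position, migrates to oxygen and gives after methanolysis the hydroxyl flanked by the ring B ether and a methoxy group.

**Step 10**
Reactants: 20 ABC phenol; 4 2,4-difluoro-6-methoxybenzaldehyde; 21 3,4,5-trimethoxyphenol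
Product: 23 permethylated pentamer aldehyde 2-methoxy-6-(3,4,5-trimethoxyphenoxy)-4-{6-[2,6-dimethoxy-4-(2,4,6-trimethoxyphenoxy)phenoxy]-2,3,4-trimethoxyphenoxy}benzaldehyde, via monofluoride 22 (not isolated)
Conditions: 20 (1 equiv), 4 (1.05 equiv), Cs2CO3, DMSO, 50 °C; then 21 (1.5 equiv), Cs2CO3, 90 °C (one pot, argon)
Reagents that add atoms: none
Why: Both ether bonds arise by addition–elimination (SNAr): the caesium phenoxide of 20 adds to the fluorine-bearing carbon para to the formyl group of 4, the formyl group takes up the negative charge of the Meisenheimer anion and fluoride leaves to give 22, after which the phenoxide of 21 repeats the sequence at the remaining ortho fluoride. The closest known reaction type is the stepwise displacement of the two fluorides of 2,4-difluorobenzaldehydes and 2,4-difluoronitrobenzenes by two different phenoxides or amines, here run in one pot. No ring is closed and no stereocentre is formed; two skeletal C–O bonds to ring D are made. The step needs site selectivity between the two fluorides and a clean order of addition: the para fluoride is the more electrophilic and the less shielded one, so the bulky, doubly flanked phenoxide of 20 should take it at 50 °C with close to one equivalent of each partner, and only the small phenoxide of 21 at 90 °C should reach the ortho site next to the formyl group. The methoxy group and the first aryloxy group are both meta to the second reacting carbon and so do not quench its activation, and the steric load of the ring C oxygen is carried by the nucleophile and not by the electrophile. The formyl group is kept as the latent middle hydroxyl of ring D, to be revealed in step 11.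

**Step 11**
Reactants: 23 permethylated pentamer aldehyde
Product: 25 permethylated pentamer phenol 2-methoxy-6-(3,4,5-trimethoxyphenoxy)-4-{6-[2,6-dimethoxy-4-(2,4,6-trimethoxyphenoxy)phenoxy]-2,3,4-trimethoxyphenoxy}phenol, via aryl formate 24 (not isolated)
Conditions: 30% H2O2, cat. H2SO4, MeOH–CH2Cl2, rt
Reagents that add atoms: hydrogen peroxide, OO
Why: Acid-catalysed Dakin oxidation of the only carbonyl group in 23, in which ring D, oxygenated at both ortho positions and the para position, migrates to oxygen and the formate is cleaved by methanol to the middle hydroxyl of ring D.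

**Step 12**
Reactants: 25 permethylated pentamer phenol
Product: 26 CNP0154768.0, 5-{6-[2,6-dihydroxy-4-(2,4,6-trihydroxyphenoxy)phenoxy]-2,3,4-trihydroxyphenoxy}-3-(3,4,5-trihydroxyphenoxy)benzene-1,2-diol
Conditions: BBr3 (excess), CH2Cl2, −78 °C to rt; then degassed H2O, argon
Reagents that add atoms: none
Why: Lewis acid ether cleavage, in which BBr3 complexes each of the twelve methoxy oxygens and bromide removes the methyl group as MeBr, while the four diaryl ether bonds offer no alkyl carbon for attack and should stay intact, so that hydrolysis frees the thirteen hydroxyls.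

**Compound list**
1 | 3,5-difluorophenol | Oc1cc(F)cc(F)c1 | starting material
2 | 3,5-difluoro-2-(hydroxymethyl)phenol (present as its magnesium salt) | OCc1c(O)cc(F)cc1F | intermediate
3 | 2,4-difluoro-6-hydroxybenzaldehyde | O=Cc1c(O)cc(F)cc1F | intermediate
4 | 2,4-difluoro-6-methoxybenzaldehyde (ring D unit, also the ring B unit) | COc1cc(F)cc(F)c1C=O | intermediate
5 | 2,4,6-trimethoxybenzaldehyde | COc1cc(OC)c(C=O)c(OC)c1 | starting material
6 | 2,4,6-trimethoxyphenyl formate | COc1cc(OC)c(OC=O)c(OC)c1 | intermediate
7 | 2,4,6-trimethoxyphenol (ring A unit) | COc1cc(OC)c(O)c(OC)c1 | intermediate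
8 | 2-fluoro-6-methoxy-4-(2,4,6-trimethoxyphenoxy)benzaldehyde | COc1cc(OC)c(Oc2cc(F)c(C=O)c(OC)c2)c(OC)c1 | intermediate
9 | 2,6-dimethoxy-4-(2,4,6-trimethoxyphenoxy)benzaldehyde (AB aldehyde) | COc1cc(OC)c(Oc2cc(OC)c(C=O)c(OC)c2)c(OC)c1 | intermediate
10 | 2,6-dimethoxy-4-(2,4,6-trimethoxyphenoxy)phenyl formate | COc1cc(OC)c(Oc2cc(OC)c(OC=O)c(OC)c2)c(OC)c1 | intermediate
11 | 2,6-dimethoxy-4-(2,4,6-trimethoxyphenoxy)phenol (AB phenol) | COc1cc(OC)c(Oc2cc(OC)c(O)c(OC)c2)c(OC)c1 | intermediate
12 | 3,4,5-trimethoxyaniline | COc1cc(N)cc(OC)c1OC | starting material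
13 | 3,4,5-trimethoxybenzenediazonium tetrafluoroborate | COc1cc([N+]#N)cc(OC)c1OC.F[B-](F)(F)F | intermediate
14 | 5-fluoro-1,2,3-trimethoxybenzene | COc1cc(F)cc(OC)c1OC | intermediate
15 | (6-fluoro-2,3,4-trimethoxyphenyl)lithium | COc1cc(F)c([Li])c(OC)c1OC | intermediate
16 | lithium (dimethylamino)(6-fluoro-2,3,4-trimethoxyphenyl)methanolate (racemic, transient) | COc1cc(F)c(C([O-])N(C)C)c(OC)c1OC.[Li+] | intermediate
17 | 6-fluoro-2,3,4-trimethoxybenzaldehyde (ring C unit) | COc1cc(F)c(C=O)c(OC)c1OC | intermediate
18 | ABC aldehyde, 6-[2,6-dimethoxy-4-(2,4,6-trimethoxyphenoxy)phenoxy]-2,3,4-trimethoxybenzaldehyde | COc1cc(OC)c(Oc2cc(OC)c(Oc3cc(OC)c(OC)c(OC)c3C=O)c(OC)c2)c(OC)c1 | intermediate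
19 | ABC formate, 6-[2,6-dimethoxy-4-(2,4,6-trimethoxyphenoxy)phenoxy]-2,3,4-trimethoxyphenyl formate | COc1cc(OC)c(Oc2cc(OC)c(Oc3cc(OC)c(OC)c(OC)c3OC=O)c(OC)c2)c(OC)c1 | intermediate
20 | ABC phenol, 6-[2,6-dimethoxy-4-(2,4,6-trimethoxyphenoxy)phenoxy]-2,3,4-trimethoxyphenol | COc1cc(OC)c(Oc2cc(OC)c(Oc3cc(OC)c(OC)c(OC)c3O)c(OC)c2)c(OC)c1 | intermediate
21 | 3,4,5-trimethoxyphenol (ring E unit) | COc1cc(O)cc(OC)c1OC | starting material
22 | 2-fluoro-6-methoxy-4-{6-[2,6-dimethoxy-4-(2,4,6-trimethoxyphenoxy)phenoxy]-2,3,4-trimethoxyphenoxy}benzaldehyde | COc1cc(OC)c(Oc2cc(OC)c(Oc3cc(OC)c(OC)c(OC)c3Oc3cc(OC)c(C=O)c(F)c3)c(OC)c2)c(OC)c1 | intermediate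
23 | permethylated pentamer aldehyde, 2-methoxy-6-(3,4,5-trimethoxyphenoxy)-4-{6-[2,6-dimethoxy-4-(2,4,6-trimethoxyphenoxy)phenoxy]-2,3,4-trimethoxyphenoxy}benzaldehyde | COc1cc(OC)c(Oc2cc(OC)c(Oc3cc(OC)c(OC)c(OC)c3Oc3cc(OC)c(C=O)c(Oc4cc(OC)c(OC)c(OC)c4)c3)c(OC)c2)c(OC)c1 | intermediate
24 | permethylated pentamer formate (formate ester of 25) | COc1cc(OC)c(Oc2cc(OC)c(Oc3cc(OC)c(OC)c(OC)c3Oc3cc(OC)c(OC=O)c(Oc4cc(OC)c(OC)c(OC)c4)c3)c(OC)c2)c(OC)c1 | intermediate
25 | permethylated pentamer phenol, 2-methoxy-6-(3,4,5-trimethoxyphenoxy)-4-{6-[2,6-dimethoxy-4-(2,4,6-trimethoxyphenoxy)phenoxy]-2,3,4-trimethoxyphenoxy}phenol | COc1cc(OC)c(Oc2cc(OC)c(Oc3cc(OC)c(OC)c(OC)c3Oc3cc(OC)c(O)c(Oc4cc(OC)c(OC)c(OC)c4)c3)c(OC)c2)c(OC)c1 | intermediate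
26 | CNP0154768.0, 5-{6-[2,6-dihydroxy-4-(2,4,6-trihydroxyphenoxy)phenoxy]-2,3,4-trihydroxyphenoxy}-3-(3,4,5-trihydroxyphenoxy)benzene-1,2-diol | Oc1cc(O)c(Oc2cc(O)c(Oc3cc(O)c(O)c(O)c3Oc3cc(O)c(O)c(Oc4cc(O)c(O)c(O)c4)c3)c(O)c2)c(O)c1 | target

**Count and risks**
Total steps: 12. Longest linear sequence: 9 steps (1, 2, 4, 5, 8, 9, 10, 11, 12, from 3,5-difluorophenol).

Step 10. The first displacement may not stay at the para fluoride alone. During the hot second stage the ring E phenoxide may also exchange with the ABC aryloxide at the para position, or the ortho fluoride may react incompletely. The fallback sets out from 3 and makes the ring E ether on the oxygen that is already in place. Chan–Lam coupling of the hydroxyl of 3 with purchased (3,4,5-trimethoxyphenyl)boronic acid (Cu(OAc)2, pyridine, 4 Å sieves, CH2Cl2, air, rt) should give 2,4-difluoro-6-(3,4,5-trimethoxyphenoxy)benzaldehyde F1. SNAr of the phenoxide of 20 at the para fluoride of F1 (Cs2CO3, DMSO, 50 °C) should give 2-fluoro-6-(3,4,5-trimethoxyphenoxy)-4-{6-[2,6-dimethoxy-4-(2,4,6-trimethoxyphenoxy)phenoxy]-2,3,4-trimethoxyphenoxy}benzaldehyde F2, which is isolated so that any isomer from ortho attack can be removed. The last ortho fluoride is then replaced by methoxide (NaOMe, MeOH–DMSO, 60 °C) as in step 4, so that no aryloxide has to be forced onto the ortho site, and the route is rejoined at 23.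

Step 8. Addition of the hindered phenoxide of 11 to the only moderately activated ring C fluoride may be slow, and the electron-rich phenoxide may degrade at the temperature required. The fallback sets out from 11 and replaces SNAr by copper catalysis. Purchased 5-bromo-1,2,3-trimethoxybenzene is formylated under Rieche conditions (Cl2CHOMe, TiCl4, CH2Cl2, 0 °C; the two open positions are equivalent) to 6-bromo-2,3,4-trimethoxybenzaldehyde F3. An Ullmann ether coupling of F3 with 11 (CuI, picolinic acid, K3PO4, DMSO, 90 °C), helped by the ortho formyl group, should then return to the route at 18.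

Step 12. Ether cleavage may stop short of all twelve methyl groups, and the liberated pyrogallol and phloroglucinol rings may oxidise in air during work-up and purification. The fallback sets out from 25 and isolates the product through a stable derivative. After the BBr3 cleavage the crude polyphenol is not purified but acetylated at once (Ac2O, pyridine) to the tridecaacetate of 26 F4. F4 can be chromatographed in air and separated from partly methylated material. Acid methanolysis (HCl in degassed MeOH, generated from AcCl, argon) then releases 26.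

**Further compounds**
F1 | step 10 | 2,4-difluoro-6-(3,4,5-trimethoxyphenoxy)benzaldehyde | COc1cc(Oc2cc(F)cc(F)c2C=O)cc(OC)c1OC
F2 | step 10 | 2-fluoro-6-(3,4,5-trimethoxyphenoxy)-4-{6-[2,6-dimethoxy-4-(2,4,6-trimethoxyphenoxy)phenoxy]-2,3,4-trimethoxyphenoxy}benzaldehyde | COc1cc(OC)c(Oc2cc(OC)c(Oc3cc(OC)c(OC)c(OC)c3Oc3cc(F)c(C=O)c(Oc4cc(OC)c(OC)c(OC)c4)c3)c(OC)c2)c(OC)c1
F3 | step 8 | 6-bromo-2,3,4-trimethoxybenzaldehyde | COc1cc(Br)c(C=O)c(OC)c1OC
F4 | step 12 | tridecaacetate of 26 | CC(=O)Oc1cc(OC(C)=O)c(Oc2cc(OC(C)=O)c(Oc3cc(OC(C)=O)c(OC(C)=O)c(OC(C)=O)c3Oc3cc(OC(C)=O)c(OC(C)=O)c(Oc4cc(OC(C)=O)c(OC(C)=O)c(OC(C)=O)c4)c3)c(OC(C)=O)c2)c(OC(C)=O)c1
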